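The tetronic acid ring (O1–C2–C3–C4–C5) is opened at its alkyl–oxygen bond O1–C5, not at the usual acyl–oxygen bond. C5 lies α to the C4 carbonyl and 1,5 to the C2 carboxyl oxygen, so it can serve as an SN2-activated α-chloro ketone carbon. In the last step fluoride unmasks a β-keto carboxylate whose oxygen displaces chloride at C5 (5-exo-tet, inversion). This turns an organocatalytically set (S)-C–Cl centre into the (R)-C5–O1 stereocentre and delivers the target. The precursor is an acyclic γ-chloro-β-keto 2-(trimethylsilyl)ethyl ester carrying the complete difuryl diene chain, built by Still–Gennari olefination, Negishi carboalumination and B-alkyl Suzuki coupling.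

Key step: step 13

Remark: ring atoms are numbered O1, C2 (lactone carbonyl), C3 (methyl-bearing), C4 (enol carbon), C5 (stereocentre); the side chain is numbered C6 onward from C5.
Remark: (2R,5R)-2,5-diphenylpyrrolidine is taken to deliver the (S)-α-chloroaldehyde; if the sense of induction is the reverse, its (2S,5S) enantiomer is used.
Remark: compounds 1, 2, 6, 7, 15, 20 and 21 are taken as commercially available.

Step 1
Reactants: 1 3-bromofuran; 2 4-bromofuran-2-carbaldehyde
Product: 4 (4-bromofuran-2-yl)(furan-3-yl)methanol (racemic), via 3-furyllithium 3 (not isolated)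
Conditions: n-BuLi, THF, −78 °C; then 2, −78 °C; aq. NH4Cl
Reagents that add atoms: none
Why: Bromine–lithium exchange gives 3-furyllithium, stable at −78 °C, whose 1,2-addition to the aldehyde should outrun exchange with the ring bromide of 2; the carbinol stereocentre is racemic and is removed in step 2.

Step 2
Reactants: 4 (4-bromofuran-2-yl)(furan-3-yl)methanol
Product: 5 4-bromo-2-(furan-3-ylmethyl)furan
Conditions: Et3SiH, CF3CO2H, CH2Cl2, −20 °C → 0 °C
Reagents that add atoms: none
Why: Ionic hydrogenation, in which acid ionises the doubly furyl-stabilised carbinol and the silane delivers hydride to the cation while the ring bromide stays inert.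

Step 3
Reactants: 6 pent-4-ynal; 7 ethyl 2-[bis(2,2,2-trifluoroethoxy)phosphoryl]propanoate
Product: 8 ethyl (2Z)-2-methylhept-2-en-6-ynoate
Conditions: KN(SiMe3)2, 18-crown-6, THF, −78 °C
Reagents that add atoms: none
Why: Still–Gennari olefination, in which the trifluoroethyl phosphonate eliminates under kinetic control to give the (Z)-trisubstituted enoate (ester cis to the chain), the geometry later needed at C7=C8 of the target.

Step 4
Reactants: 8 ethyl (2Z)-2-methylhept-2-en-6-ynoate
Product: 9 (2Z)-2-methylhept-2-en-6-yn-1-ol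
Conditions: i-Bu2AlH (2.2 equiv), CH2Cl2, −78 °C; aq. KNaC4H4O6
Reagents that add atoms: none
Why: Hydride reduction of the conjugated ester at low temperature should give the allylic alcohol without touching the alkyne or the alkene geometry.

Step 5
Reactants: 9 (2Z)-2-methylhept-2-en-6-yn-1-ol
Product: 11 (2Z,6E)-2,6-dimethylnona-2,6,8-trien-1-ol, via alkenylalane 10 (not isolated)
Conditions: Me3Al (3.5 equiv), Cp2ZrCl2 (25 mol%), CH2Cl2, 0 °C → rt; then vinyl bromide, Pd(PPh3)4 (5 mol%), ZnCl2, THF, rt
Reagents that add atoms: trimethylaluminium, C[Al](C)C; vinyl bromide, C=CBr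
Why: Negishi zirconium-catalysed carboalumination adds methyl and aluminium syn across the terminal alkyne (methyl to the internal carbon), and the alkenylalane is then cross-coupled with vinyl bromide under zerovalent palladium with retention, which fixes the (E)-trisubstituted alkene while the hydroxyl is carried as its aluminium alkoxide.

Step 6
Reactants: 11 (2Z,6E)-2,6-dimethylnona-2,6,8-trien-1-ol; 5 4-bromo-2-(furan-3-ylmethyl)furan
Product: 13 (2Z,6E)-9-[5-(furan-3-ylmethyl)furan-3-yl]-2,6-dimethylnona-2,6-dien-1-ol, via alkylborane 12 (not isolated)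
Conditions: 9-BBN (2.2 equiv), THF, 0 °C → rt; then 5, Pd(dppf)Cl2 (5 mol%), K3PO4 (aq.), DMF, 50 °C
Reagents that add atoms: none
Why: B-alkyl Suzuki–Miyaura coupling, in which 9-BBN (one equivalent being consumed by the hydroxyl) should hydroborate only the monosubstituted vinyl terminus of the diene at its terminal carbon and the alkylborane then couples with the bromofuran, leaving both trisubstituted alkenes untouched.

Step 7
Reactants: 13 (2Z,6E)-9-[5-(furan-3-ylmethyl)furan-3-yl]-2,6-dimethylnona-2,6-dien-1-ol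
Product: 14 4-[(3E,7Z)-9-bromo-4,8-dimethylnona-3,7-dien-1-yl]-2-(furan-3-ylmethyl)furan
Conditions: CBr4, PPh3, 2,6-lutidine, CH2Cl2, −20 °C
Reagents that add atoms: carbon tetrabromide, BrC(Br)(Br)Br
Why: Appel bromination, in which bromide displaces the alkoxyphosphonium by SN2 at the primary allylic carbon under cold, buffered conditions that should preserve the (Z) geometry and the furans.

Step 8
Reactants: 14 4-[(3E,7Z)-9-bromo-4,8-dimethylnona-3,7-dien-1-yl]-2-(furan-3-ylmethyl)furan; 15 acetaldehyde N,N-dimethylhydrazone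
Product: 18 (4Z,8E)-11-[5-(furan-3-ylmethyl)furan-3-yl]-4,8-dimethylundeca-4,8-dienal, via lithiated hydrazone 16 (not isolated), via alkylated hydrazone 17 (not isolated)
Conditions: LiN(i-Pr)2, THF, 0 °C; then 14, −78 °C → 0 °C; then aq. oxalic acid, Et2O, rt
Reagents that add atoms: water, O
Why: Aza-enolate alkylation of the metalated hydrazone by SN2 at the primary allylic bromide without allylic transposition, followed by mild two-phase hydrolysis, adds the two-carbon aldehyde unit that becomes C4 and C5.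

Step 9
Reactants: 18 (4Z,8E)-11-[5-(furan-3-ylmethyl)furan-3-yl]-4,8-dimethylundeca-4,8-dienal
Product: 19 (2S,4Z,8E)-2-chloro-11-[5-(furan-3-ylmethyl)furan-3-yl]-4,8-dimethylundeca-4,8-dienal
Conditions: N-chlorosuccinimide (1.2 equiv), (2R,5R)-2,5-diphenylpyrrolidine (10 mol%), CH2Cl2, 0 °C → rt; pentane, filtration; used at once
Reagents that add atoms: N-chlorosuccinimide, O=C1CCC(=O)N1Cl
Why: Enamine organocatalysis (asymmetric α-chlorination of an aldehyde), in which the C2-symmetric amine exposes one enamine face to the chlorine donor so that the (S)-C–Cl centre (future C5) is set by catalyst control, the enamine being far more nucleophilic than the furans or alkenes.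

Step 10
Reactants: 20 propanoyl chloride; 21 2-(trimethylsilyl)ethanol
Product: 22 2-(trimethylsilyl)ethyl propanoate
Conditions: Et3N, DMAP (cat.), CH2Cl2, 0 °C → rt
Reagents that add atoms: none
Why: Acyl substitution of an acid chloride by the alcohol under nucleophilic catalysis.

Step 11
Reactants: 22 2-(trimethylsilyl)ethyl propanoate; 19 (2S,4Z,8E)-2-chloro-11-[5-(furan-3-ylmethyl)furan-3-yl]-4,8-dimethylundeca-4,8-dienal
Product: 24 2-(trimethylsilyl)ethyl (4S,6Z,10E)-4-chloro-13-[5-(furan-3-ylmethyl)furan-3-yl]-3-hydroxy-2,6,10-trimethyltrideca-6,10-dienoate (C2/C3 epimer mixture), via lithium enolate 23 (not isolated)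
Conditions: LiN(i-Pr)2, THF, −78 °C; then 19, −78 °C; aq. NH4Cl at −78 °C
Reagents that add atoms: none
Why: Lithium ester enolate aldol addition, fast enough at −78 °C that the enolisable α-chloroaldehyde should not be deprotonated; the new C2 and C3 centres form as a mixture that is erased in steps 12 and 13, and the C–Cl centre is untouched.

Step 12
Reactants: 24 2-(trimethylsilyl)ethyl (4S,6Z,10E)-4-chloro-13-[5-(furan-3-ylmethyl)furan-3-yl]-3-hydroxy-2,6,10-trimethyltrideca-6,10-dienoate
Product: 25 2-(trimethylsilyl)ethyl (4S,6Z,10E)-4-chloro-13-[5-(furan-3-ylmethyl)furan-3-yl]-2,6,10-trimethyl-3-oxotrideca-6,10-dienoate (C2 epimer mixture)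
Conditions: Dess–Martin periodinane, NaHCO3, CH2Cl2, 0 °C → rt
Reagents that add atoms: none
Why: Dess–Martin oxidation of the secondary alcohol under buffered, non-basic conditions should give the β-keto ester (all C3-hydroxy epimers converge) without enolising the chlorine-bearing carbon.

Step 13
Reactants: 25 2-(trimethylsilyl)ethyl (4S,6Z,10E)-4-chloro-13-[5-(furan-3-ylmethyl)furan-3-yl]-2,6,10-trimethyl-3-oxotrideca-6,10-dienoate
Product: 28 (5R)-5-[(2Z,6E)-9-[5-(furan-3-ylmethyl)furan-3-yl]-2,6-dimethylnona-2,6-dien-1-yl]-4-hydroxy-3-methylfuran-2(5H)-one, via carboxylate 26 (not isolated), via tetronate salt 27 (not isolated)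
Conditions: Bu4NF (2.5 equiv), THF, 0 °C → rt; then cold 0.5 M HCl
Reagents that add atoms: none
Why: Fluoride attacks silicon and the ester fragments to ethylene, Me3SiF and the β-keto carboxylate 26, whose oxygen (O1) then displaces chloride at C5 in an intramolecular SN2 reaction accelerated by the adjacent C4 carbonyl; the furan-2,4-dione formed enolises to the tetronate 27, which is protonated on work-up. The closest known reaction type is the classical tetronic acid synthesis by O-alkylative cyclisation of γ-halo acetoacetates. The five-membered ring closes in the 5-exo-tet mode. The C5 stereocentre is controlled by the substrate, since backside attack inverts the (S)-C–Cl centre to the (R)-C–O centre. The step needs O- over C-alkylation (the enolate carbon C3 could only close a three-membered ring) and no epimerisation at C5 before closure, which the more acidic C3–H should secure because its enolate shields C5–H from deprotonation; after closure the tetronate anion makes C5–H non-acidic.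

Compound list
1 | 3-bromofuran | Brc1ccoc1 | starting material
2 | 4-bromofuran-2-carbaldehyde | O=Cc1cc(Br)co1 | starting material
3 | 3-furyllithium (not isolated) | [Li]c1ccoc1 | intermediate
4 | (4-bromofuran-2-yl)(furan-3-yl)methanol (racemic) | OC(c1ccoc1)c1cc(Br)co1 | intermediate
5 | 4-bromo-2-(furan-3-ylmethyl)furan | Brc1coc(Cc2ccoc2)c1 | intermediate
6 | pent-4-ynal | C#CCCC=O | starting material
7 | ethyl 2-[bis(2,2,2-trifluoroethoxy)phosphoryl]propanoate | CCOC(=O)C(C)P(=O)(OCC(F)(F)F)OCC(F)(F)F | starting material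
8 | ethyl (2Z)-2-methylhept-2-en-6-ynoate | CCOC(=O)/C(C)=C\CCC#C | intermediate
9 | (2Z)-2-methylhept-2-en-6-yn-1-ol | OC/C(C)=C\CCC#C | intermediate
10 | dimethyl[(1E,5Z)-7-(dimethylalumanyloxy)-2,6-dimethylhepta-1,5-dien-1-yl]alumane (not isolated) | C[Al](C)OC/C(C)=C\CC/C(C)=C/[Al](C)C | intermediate
11 | (2Z,6E)-2,6-dimethylnona-2,6,8-trien-1-ol | OC/C(C)=C\CC/C(C)=C/C=C | intermediate
12 | B-alkyl-9-BBN of 11 with the hydroxyl as its 9-BBN borinate (not isolated) | O(B1C2CCCC1CCC2)C/C(C)=C\CC/C(C)=C/CCB1C2CCCC1CCC2 | intermediate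
13 | (2Z,6E)-9-[5-(furan-3-ylmethyl)furan-3-yl]-2,6-dimethylnona-2,6-dien-1-ol | OC/C(C)=C\CC/C(C)=C/CCc1coc(Cc2ccoc2)c1 | intermediate
14 | 4-[(3E,7Z)-9-bromo-4,8-dimethylnona-3,7-dien-1-yl]-2-(furan-3-ylmethyl)furan | BrC/C(C)=C\CC/C(C)=C/CCc1coc(Cc2ccoc2)c1 | intermediate
15 | acetaldehyde N,N-dimethylhydrazone | CC=NN(C)C | starting material
16 | lithiated acetaldehyde N,N-dimethylhydrazone (not isolated) | [Li]CC=NN(C)C | intermediate
17 | N,N-dimethylhydrazone of aldehyde 18 (not isolated) | CN(C)N=CCC/C(C)=C\CC/C(C)=C/CCc1coc(Cc2ccoc2)c1 | intermediate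
18 | (4Z,8E)-11-[5-(furan-3-ylmethyl)furan-3-yl]-4,8-dimethylundeca-4,8-dienal | O=CCC/C(C)=C\CC/C(C)=C/CCc1coc(Cc2ccoc2)c1 | intermediate
19 | (2S,4Z,8E)-2-chloro-11-[5-(furan-3-ylmethyl)furan-3-yl]-4,8-dimethylundeca-4,8-dienal | O=C[C@@H](Cl)C/C(C)=C\CC/C(C)=C/CCc1coc(Cc2ccoc2)c1 | intermediate
20 | propanoyl chloride | CCC(=O)Cl | starting material
21 | 2-(trimethylsilyl)ethanol | C[Si](C)(C)CCO | starting material
22 | 2-(trimethylsilyl)ethyl propanoate | CCC(=O)OCC[Si](C)(C)C | intermediate
23 | lithium enolate of 22 (not isolated) | CC=C(O[Li])OCC[Si](C)(C)C | intermediate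
24 | 2-(trimethylsilyl)ethyl (4S,6Z,10E)-4-chloro-13-[5-(furan-3-ylmethyl)furan-3-yl]-3-hydroxy-2,6,10-trimethyltrideca-6,10-dienoate (C2/C3 epimer mixture) | CC(C(O)[C@@H](Cl)C/C(C)=C\CC/C(C)=C/CCc1coc(Cc2ccoc2)c1)C(=O)OCC[Si](C)(C)C | intermediate
25 | 2-(trimethylsilyl)ethyl (4S,6Z,10E)-4-chloro-13-[5-(furan-3-ylmethyl)furan-3-yl]-2,6,10-trimethyl-3-oxotrideca-6,10-dienoate (C2 epimer mixture) | CC(C(=O)[C@@H](Cl)C/C(C)=C\CC/C(C)=C/CCc1coc(Cc2ccoc2)c1)C(=O)OCC[Si](C)(C)C | intermediate
26 | tetrabutylammonium (4S,6Z,10E)-4-chloro-13-[5-(furan-3-ylmethyl)furan-3-yl]-2,6,10-trimethyl-3-oxotrideca-6,10-dienoate (not isolated) | CC(C(=O)[C@@H](Cl)C/C(C)=C\CC/C(C)=C/CCc1coc(Cc2ccoc2)c1)C(=O)[O-].CCCC[N+](CCCC)(CCCC)CCCC | intermediate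
27 | tetrabutylammonium salt of 28 (tetronate, not isolated) | CC1=C([O-])[C@@H](C/C(C)=C\CC/C(C)=C/CCc2coc(Cc3ccoc3)c2)OC1=O.CCCC[N+](CCCC)(CCCC)CCCC | intermediate
28 | (5R)-5-[(2Z,6E)-9-[5-(furan-3-ylmethyl)furan-3-yl]-2,6-dimethylnona-2,6-dien-1-yl]-4-hydroxy-3-methylfuran-2(5H)-one | CC1=C(O)[C@@H](C/C(C)=C\CC/C(C)=C/CCc2coc(Cc3ccoc3)c2)OC1=O | target

Total step count: 13. Longest linear sequence: 10 steps (steps 3, 4, 5, 6, 7, 8, 9, 11, 12, 13, from pent-4-ynal 6 to 28).

Steps most likely to fail

1. Step 13 (key step). The α-chloro ketone may epimerise at C5 by enolisation under the basic fluoride conditions, or fluoride may displace chloride intermolecularly before the carboxylate is unmasked. Fallback, setting out from 19 and returning at 28: the ring is closed instead at C3–C4 by a Dieckmann cyclisation after the C5–O bond has been made intermolecularly. Pinnick oxidation of 19 (NaClO2, NaH2PO4, 2-methylbut-2-ene, t-BuOH/H2O) gives (2S,4Z,8E)-2-chloro-11-[5-(furan-3-ylmethyl)furan-3-yl]-4,8-dimethylundeca-4,8-dienoic acid F1. Trimethylsilyldiazomethane in MeOH/toluene gives its methyl ester F2. Caesium propanoate in DMF displaces chloride with inversion to give methyl (2R,4Z,8E)-11-[5-(furan-3-ylmethyl)furan-3-yl]-4,8-dimethyl-2-(propanoyloxy)undeca-4,8-dienoate F3. Treatment with LiN(SiMe3)2 in THF at −78 °C → 0 °C and acidic work-up should then give 28.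

2. Step 9. The chlorine donor may attack the electron-rich furan rings, and the α-chloroaldehyde may lose enantiopurity through enamine or enol exchange. Fallback, setting out from 18 and returning at 25: the chlorine is introduced at the acid oxidation level with a milder chlorine donor and a configurationally more robust product. Pinnick oxidation of 18 gives (4Z,8E)-11-[5-(furan-3-ylmethyl)furan-3-yl]-4,8-dimethylundeca-4,8-dienoic acid F4. 1-Chloro-N,N,2-trimethylprop-1-en-1-amine in CH2Cl2 converts it under neutral conditions into the acid chloride F5. Cinchona-alkaloid-catalysed asymmetric α-chlorination of the acid chloride (O-benzoylquinine or its quinidine pseudoenantiomer, whichever gives the (S) sense; 2,3,4,5,6,6-hexachlorocyclohexa-2,4-dien-1-one; hindered amine base; THF, −78 °C) gives pentachlorophenyl (2S,4Z,8E)-2-chloro-11-[5-(furan-3-ylmethyl)furan-3-yl]-4,8-dimethylundeca-4,8-dienoate F6. Crossed Claisen condensation of F6 with two equivalents of enolate 23 at −78 °C should give 25.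

3. Step 6. The free hydroxyl consumes borane and the diene may be hydroborated incompletely or at the wrong position; slow oxidative addition into the electron-rich bromofuran may let the alkylborane decompose by protodeboronation. Fallback, setting out from 5 and 10 and returning at 13: the roles of the partners are exchanged. Bromide 5 is vinylated (potassium vinyltrifluoroborate, Pd(dppf)Cl2, Et3N, n-PrOH, 80 °C) to 4-ethenyl-2-(furan-3-ylmethyl)furan F7. Alane 10 is quenched with I2 instead of being coupled, giving (2Z,6E)-7-iodo-2,6-dimethylhepta-2,6-dien-1-ol F8. Hydroboration of F7 with 9-BBN gives 9-{2-[5-(furan-3-ylmethyl)furan-3-yl]ethyl}-9-borabicyclo[3.3.1]nonane F9, which is coupled with the reactive alkenyl iodide F8 (Pd(dppf)Cl2, K3PO4 aq., DMF, rt) to give 13.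

Further compounds
F1 | step 13 | (2S,4Z,8E)-2-chloro-11-[5-(furan-3-ylmethyl)furan-3-yl]-4,8-dimethylundeca-4,8-dienoic acid | OC(=O)[C@@H](Cl)C/C(C)=C\CC/C(C)=C/CCc1coc(Cc2ccoc2)c1
F2 | step 13 | methyl (2S,4Z,8E)-2-chloro-11-[5-(furan-3-ylmethyl)furan-3-yl]-4,8-dimethylundeca-4,8-dienoate | COC(=O)[C@@H](Cl)C/C(C)=C\CC/C(C)=C/CCc1coc(Cc2ccoc2)c1
F3 | step 13 | methyl (2R,4Z,8E)-11-[5-(furan-3-ylmethyl)furan-3-yl]-4,8-dimethyl-2-(propanoyloxy)undeca-4,8-dienoate | COC(=O)[C@H](OC(=O)CC)C/C(C)=C\CC/C(C)=C/CCc1coc(Cc2ccoc2)c1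
F4 | step 9 | (4Z,8E)-11-[5-(furan-3-ylmethyl)furan-3-yl]-4,8-dimethylundeca-4,8-dienoic acid | OC(=O)CC/C(C)=C\CC/C(C)=C/CCc1coc(Cc2ccoc2)c1
F5 | step 9 | (4Z,8E)-11-[5-(furan-3-ylmethyl)furan-3-yl]-4,8-dimethylundeca-4,8-dienoyl chloride | ClC(=O)CC/C(C)=C\CC/C(C)=C/CCc1coc(Cc2ccoc2)c1
F6 | step 9 | pentachlorophenyl (2S,4Z,8E)-2-chloro-11-[5-(furan-3-ylmethyl)furan-3-yl]-4,8-dimethylundeca-4,8-dienoate | O=C(Oc1c(Cl)c(Cl)c(Cl)c(Cl)c1Cl)[C@@H](Cl)C/C(C)=C\CC/C(C)=C/CCc1coc(Cc2ccoc2)c1
F7 | step 6 | 4-ethenyl-2-(furan-3-ylmethyl)furan | C=Cc1coc(Cc2ccoc2)c1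
F8 | step 6 | (2Z,6E)-7-iodo-2,6-dimethylhepta-2,6-dien-1-ol | OC/C(C)=C\CC/C(C)=C/I
F9 | step 6 | 9-{2-[5-(furan-3-ylmethyl)furan-3-yl]ethyl}-9-borabicyclo[3.3.1]nonane | C(Cc1coc(Cc2ccoc2)c1)B1C2CCCC1CCC2
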